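**Retrosynthetic overview**

- Locants: ring A = bromocyclohexanol (C1 carbinol, C3 CMe2, C4 CHBr); C7 = linking CH2; ring B = cyclopentane (C8 bears C7, C9, C10, C11 quaternary, C12 ring-fusion CH); ring C = cyclohexane (C11, C12, C13 = C(Me)–O, C14, C15, C16 = CHBr); ring D = γ-lactone (C11–C17(=O)–O–C13).
- C16–Br goes in last by hydrogen-atom-transfer hydrobromination of a C15=C16 olefin. Before that, the C1–C7 bond is made by electroreductive ketyl–olefin coupling of (R)-4-bromo-3,3-dimethylcyclohexanone (ring A) with the exocyclic C8=C7 methylene of the B/C/D tricycle; this also sets C1 and C8.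
- Enabling feature: C1 is a tertiary carbinol joined through an unbranched CH2 (C7) to a methine (C8) of ring B. This C(OH)–CH2–CH unit is the retron of anti-Markovnikov ketyl addition to a 1,1-disubstituted exocyclic olefin; the axial C3 methyl of ring A and the cup shape of the cis-fused B/C/D system supply the facial bias at C1 and C8.
- B/C/D tricycle: rings B and D close together in one gold-catalysed enyne carbocyclisation with amide-oxygen capture (C8–C12 and O–C13) on a cyclohexa-1,4-diene (ring C) made by auxiliary-controlled asymmetric Birch reduction–alkylation of a 2-methoxy-5-methylbenzamide (sets C11).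
- Ring A ketone: catalytic asymmetric bromolactonisation of 5-methylhex-4-enoic acid (sets C4), lactone methylenation, O-to-C rearrangement. Ring order: C (from the arene), then B and D together; A separately; A joined to B in the penultimate step.

Key step: step 11

Assumption: the sense of asymmetric induction in step 5 is taken to follow precedent for this auxiliary family; if it is opposite, the antipodal auxiliary is used and nothing else changes. In step 1, one calibration run settles the choice of catalyst enantiomer.

**Step 1**
Reactants: 1 5-methylhex-4-enoic acid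
Product: 2 (5R)-5-bromo-6,6-dimethyloxan-2-one
Conditions: 2,4,4,6-tetrabromocyclohexa-2,5-dien-1-one (1.2 equiv), BINOL-derived bifunctional amidine catalyst (10 mol%, the enantiomer that gives the (5R)-lactone), toluene/CH2Cl2, −50 °C
Reagents that add atoms: 2,4,4,6-tetrabromocyclohexa-2,5-dien-1-one, O=C1C(Br)=CC(Br)(Br)C=C1Br
Why: Catalyst-controlled 6-endo bromolactonisation (asymmetric halolactonisation): the carboxylate opens the catalyst-bound bromonium ion anti at the tertiary carbon, so the C–Br stereocentre (the future C4, R) is set by the catalyst.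

**Step 2**
Reactants: 2 (5R)-5-bromo-6,6-dimethyloxan-2-one
Product: 3 (3R)-3-bromo-2,2-dimethyl-6-methylideneoxane
Conditions: Cp2TiMe2 (2 equiv), toluene, 65 °C, dark; filtration through basic alumina
Reagents that add atoms: dimethyltitanocene Cp2TiMe2, C[Ti](C)(C1C=CC=C1)C1C=CC=C1
Why: Carbonyl methylenation of the lactone by Cp2Ti=CH2 generated thermally from Cp2TiMe2 (titanium-carbene olefination) should give the exocyclic enol ether, tolerates the secondary bromide and does not touch the stereocentre.

**Step 3**
Reactants: 3 (3R)-3-bromo-2,2-dimethyl-6-methylideneoxane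
Product: 4 (4R)-4-bromo-3,3-dimethylcyclohexan-1-one
Conditions: Me2AlCl (1.2 equiv), CH2Cl2, −78 → −20 °C; aq. NaHCO3
Reagents that add atoms: none
Why: Proposed new method: coordination of Me2AlCl to the ring oxygen should trigger heterolysis of the tertiary C–O bond with anchimeric help from the anti-periplanar equatorial bromide, giving a bromonium/aluminium enolate ion pair that recloses by C-alkylation at the tertiary carbon anti to bromine (six-membered ring), so the C–Br bond is never broken and its configuration is kept; the closest known reaction types are the Petasis–Ferrier and aluminium-promoted [1,3] O-to-C rearrangements of cyclic enol ethers and bromonium-induced cyclisations onto enol derivatives.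

**Step 4**
Reactants: 5 2-methoxy-5-methylbenzoic acid; 6 (2R)-2-(methoxymethyl)pyrrolidine
Product: 8 [(2R)-2-(methoxymethyl)pyrrolidin-1-yl](2-methoxy-5-methylphenyl)methanone, via acid chloride 7 (not isolated)
Conditions: (COCl)2, cat. DMF, CH2Cl2, 0 °C → rt; then 6, Et3N, CH2Cl2, 0 °C
Reagents that add atoms: none
Why: Acylation of the secondary amine by the acid chloride made in situ (Schotten–Baumann-type amide formation) installs the auxiliary without touching its stereocentre.

**Step 5**
Reactants: 8 [(2R)-2-(methoxymethyl)pyrrolidin-1-yl](2-methoxy-5-methylphenyl)methanone; 9 4-iodo-1-(trimethylsilyl)but-1-yne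
Product: 11 [(1S)-2-methoxy-5-methyl-1-[4-(trimethylsilyl)but-3-yn-1-yl]cyclohexa-2,5-dien-1-yl][(2R)-2-(methoxymethyl)pyrrolidin-1-yl]methanone, via potassium amide enolate 10 (not isolated)
Conditions: K (2.2 equiv), NH3(l)/THF, t-BuOH (1 equiv), −78 °C; piperylene; then 9, −78 °C → rt
Reagents that add atoms: none
Why: Auxiliary-controlled asymmetric Birch reduction–alkylation: dissolving-metal reduction gives the chelated 1,4-dihydro amide enolate 10, whose geometry is fixed by the ortho-methoxy group and which should be alkylated by the primary iodide on the face left open by the methoxymethyl arm, setting the quaternary centre C11.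

**Step 6**
Reactants: 11 [(1S)-2-methoxy-5-methyl-1-[4-(trimethylsilyl)but-3-yn-1-yl]cyclohexa-2,5-dien-1-yl][(2R)-2-(methoxymethyl)pyrrolidin-1-yl]methanone
Product: 12 (2S)-2-[(2R)-2-(methoxymethyl)pyrrolidine-1-carbonyl]-4-methyl-2-[4-(trimethylsilyl)but-3-yn-1-yl]cyclohex-3-en-1-one
Conditions: 1 M HCl, THF, 0 °C
Reagents that add atoms: water, O
Why: Mild acid hydrolysis of the enol ether, much faster than protonation of the trisubstituted olefin, unmasks the C16 ketone; C11 is quaternary and cannot epimerise.

**Step 7**
Reactants: 12 (2S)-2-[(2R)-2-(methoxymethyl)pyrrolidine-1-carbonyl]-4-methyl-2-[4-(trimethylsilyl)but-3-yn-1-yl]cyclohex-3-en-1-one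
Product: 14 (6S)-6-[(2R)-2-(methoxymethyl)pyrrolidine-1-carbonyl]-4-methyl-6-[4-(trimethylsilyl)but-3-yn-1-yl]cyclohexa-1,4-dien-1-yl trifluoromethanesulfonate, via potassium enolate 13 (not isolated)
Conditions: KN(SiMe3)2, THF, −78 °C; then PhNTf2, −78 → 0 °C
Reagents that add atoms: N-phenylbis(trifluoromethanesulfonimide), O=S(=O)(N(c1ccccc1)S(=O)(=O)C(F)(F)F)C(F)(F)F
Why: Enolisation is possible only towards C15 because C11 is quaternary, and O-sulfonylation of enolate 13 gives a single enol triflate (enol triflate formation).

**Step 8**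
Reactants: 14 (6S)-6-[(2R)-2-(methoxymethyl)pyrrolidine-1-carbonyl]-4-methyl-6-[4-(trimethylsilyl)but-3-yn-1-yl]cyclohexa-1,4-dien-1-yl trifluoromethanesulfonate
Product: 15 [(1R)-3-methyl-1-[4-(trimethylsilyl)but-3-yn-1-yl]cyclohexa-2,5-dien-1-yl][(2R)-2-(methoxymethyl)pyrrolidin-1-yl]methanone
Conditions: Pd(OAc)2 (5 mol%), PPh3, n-Bu3N, HCO2H, DMF, 60 °C
Reagents that add atoms: none
Why: Palladium-catalysed formate reduction of the enol triflate (oxidative addition to zerovalent palladium, formate-to-hydride exchange, reductive elimination) replaces OTf by H and should leave the silylated alkyne and the skipped diene intact.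

**Step 9**
Reactants: 15 [(1R)-3-methyl-1-[4-(trimethylsilyl)but-3-yn-1-yl]cyclohexa-2,5-dien-1-yl][(2R)-2-(methoxymethyl)pyrrolidin-1-yl]methanone
Product: 16 [(1R)-1-(but-3-yn-1-yl)-3-methylcyclohexa-2,5-dien-1-yl][(2R)-2-(methoxymethyl)pyrrolidin-1-yl]methanone
Conditions: K2CO3 (cat.), MeOH, rt
Reagents that add atoms: none
Why: Base-mediated protodesilylation frees the terminal alkyne needed for gold activation.

**Step 10**
Reactants: 16 [(1R)-1-(but-3-yn-1-yl)-3-methylcyclohexa-2,5-dien-1-yl][(2R)-2-(methoxymethyl)pyrrolidin-1-yl]methanone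
Product: 18 (11R,12S,13S)-olefinic tricyclic lactone (rings B, C and D of the target with exocyclic C8=C7 methylene and C15=C16 double bond; no bromine), via tricyclic iminium ether 17 (not isolated)
Conditions: (t-Bu)2(2-biphenylyl)PAu(NCMe)SbF6 (5 mol%), AcOH (2 equiv), H2O (5 equiv), CH2Cl2, rt; aq. NaHCO3
Reagents that add atoms: water, O
Why: Gold-catalysed 5-exo-dig enyne carbocyclisation with anti capture by an oxygen nucleophile: the gold-bound alkyne is attacked through C12 of the more nucleophilic trisubstituted olefin from the face of the tether, the amide oxygen closes ring D on the developing tertiary C13 cation from the opposite face (fixing H-12 cis to C17 and C13 relative to C11), protodeauration leaves the exocyclic methylene, and hydrolysis of iminium ether 17 releases the auxiliary.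

**Step 11**
Reactants: 18 (11R,12S,13S)-olefinic tricyclic lactone; 4 (4R)-4-bromo-3,3-dimethylcyclohexan-1-one
Product: 19 (1R,4R,8R,11R,12S,13S)-tertiary alcohol (the target skeleton with rings A–D complete and a C15=C16 double bond in place of the C16 bromide)
Conditions: undivided cell, Zn anode, Sn cathode, n-Bu4NBr, DMF, constant current (10 mA), rt, 4 (3 equiv); aqueous work-up
Reagents that add atoms: none
Why: Cathodic one-electron reduction of ketone 4, activated by divalent zinc from the anode, gives a ketyl radical anion that adds to the unsubstituted terminus C7 of the exocyclic olefin of 18; the tertiary C8 radical is then reduced and protonated (or takes up a hydrogen atom) and work-up frees the alcohol. The closest known reaction type is the electroreductive ketone–olefin coupling of unactivated alkenes at a tin cathode with a sacrificial zinc anode, a reverse-polarity route to tertiary alcohols. No ring is closed. C1 is set by C–C bond formation on the equatorial side of the ketyl carbon, anti to the axial C3 methyl of the chair that keeps C4–Br equatorial, which leaves the hydroxyl axial and cis to bromine; C8 is set by hydrogen delivery to the convex face of ring B (the face of H-12 and the C17 carbonyl), which places C7 on the concave face cis to C13. The step needs site selectivity for the 1,1-disubstituted C8=C7 olefin over the internal C15=C16 olefin (addition at an unhindered CH2 giving a tertiary radical) and reduction of the ketone in preference to the neopentyl-type secondary C–Br bond (ketone in excess and Lewis-acid activated, charge limited), besides the two facial selectivities named.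

**Step 12**
Reactants: 19 (1R,4R,8R,11R,12S,13S)-tertiary alcohol
Product: 20 CNP0282702.1
Conditions: Co(acac)2 (0.3 equiv), t-BuOOH (0.3 equiv), Et3SiH, TsBr, n-PrOH/CH2Cl2, rt
Reagents that add atoms: 4-methylbenzenesulfonyl bromide, Cc1ccc(cc1)S(=O)(=O)Br
Why: Metal-hydride hydrogen-atom-transfer hydrobromination: the cobalt hydride should deliver H to the less hindered C15 (C16 is flanked by the quaternary C11), and the C16 radical should take bromine from TsBr on the equatorial side, away from the syn-axial C8 of ring B, giving the equatorial 16R bromide cis to C17.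

**Compound list**

1 | 5-methylhex-4-enoic acid | CC(C)=CCCC(=O)O | starting material
2 | (5R)-5-bromo-6,6-dimethyloxan-2-one | O=C1CC[C@@H](Br)C(C)(C)O1 | intermediate
3 | (3R)-3-bromo-2,2-dimethyl-6-methylideneoxane | C=C1CC[C@@H](Br)C(C)(C)O1 | intermediate
4 | (4R)-4-bromo-3,3-dimethylcyclohexan-1-one | O=C1CC[C@@H](Br)C(C)(C)C1 | intermediate
5 | 2-methoxy-5-methylbenzoic acid | COc1ccc(C)cc1C(=O)O | starting material
6 | (2R)-2-(methoxymethyl)pyrrolidine | COC[C@H]1CCCN1 | starting material
7 | 2-methoxy-5-methylbenzoyl chloride | COc1ccc(C)cc1C(=O)Cl | intermediate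
8 | [(2R)-2-(methoxymethyl)pyrrolidin-1-yl](2-methoxy-5-methylphenyl)methanone | COC[C@H]1CCCN1C(=O)c1cc(C)ccc1OC | intermediate
9 | 4-iodo-1-(trimethylsilyl)but-1-yne | C[Si](C)(C)C#CCCI | starting material
10 | potassium enolate of the 1,4-dihydrobenzamide | COC[C@H]1CCCN1C([O-])=C1C=C(C)CC=C1OC.[K+] | intermediate
11 | [(1S)-2-methoxy-5-methyl-1-[4-(trimethylsilyl)but-3-yn-1-yl]cyclohexa-2,5-dien-1-yl][(2R)-2-(methoxymethyl)pyrrolidin-1-yl]methanone | C[Si](C)(C)C#CCC[C@@]1(C(=O)N2CCC[C@@H]2COC)C(OC)=CCC(C)=C1 | intermediate
12 | (2S)-2-[(2R)-2-(methoxymethyl)pyrrolidine-1-carbonyl]-4-methyl-2-[4-(trimethylsilyl)but-3-yn-1-yl]cyclohex-3-en-1-one | C[Si](C)(C)C#CCC[C@@]1(C(=O)N2CCC[C@@H]2COC)C(=O)CCC(C)=C1 | intermediate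
13 | potassium enolate of 12 | C[Si](C)(C)C#CCC[C@@]1(C(=O)N2CCC[C@@H]2COC)C([O-])=CCC(C)=C1.[K+] | intermediate
14 | (6S)-6-[(2R)-2-(methoxymethyl)pyrrolidine-1-carbonyl]-4-methyl-6-[4-(trimethylsilyl)but-3-yn-1-yl]cyclohexa-1,4-dien-1-yl trifluoromethanesulfonate | C[Si](C)(C)C#CCC[C@@]1(C(=O)N2CCC[C@@H]2COC)C(OS(=O)(=O)C(F)(F)F)=CCC(C)=C1 | intermediate
15 | [(1R)-3-methyl-1-[4-(trimethylsilyl)but-3-yn-1-yl]cyclohexa-2,5-dien-1-yl][(2R)-2-(methoxymethyl)pyrrolidin-1-yl]methanone | C[Si](C)(C)C#CCC[C@@]1(C(=O)N2CCC[C@@H]2COC)C=CCC(C)=C1 | intermediate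
16 | [(1R)-1-(but-3-yn-1-yl)-3-methylcyclohexa-2,5-dien-1-yl][(2R)-2-(methoxymethyl)pyrrolidin-1-yl]methanone | C#CCC[C@@]1(C(=O)N2CCC[C@@H]2COC)C=CCC(C)=C1 | intermediate
17 | tricyclic iminium ether acetate (ring D closed through the amide oxygen; C17 still bonded to the pyrrolidinium nitrogen) | C=C1CC[C@@]23C(=[N+]4CCC[C@@H]4COC)O[C@@](C)(CC=C2)[C@@H]13.CC(=O)[O-] | intermediate
18 | (11R,12S,13S)-olefinic tricyclic lactone (exocyclic C8=C7 methylene, C15=C16 double bond) | C=C1CC[C@@]23C(=O)O[C@@](C)(CC=C2)[C@@H]13 | intermediate
19 | (1R,4R,8R,11R,12S,13S)-tertiary alcohol with C15=C16 double bond | CC1(C)C[C@](O)(C[C@H]2CC[C@@]34C(=O)O[C@@](C)(CC=C3)[C@@H]24)CC[C@H]1Br | intermediate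
20 | CNP0282702.1 | CC1(C)C[C@](O)(C[C@H]2CC[C@@]34C(=O)O[C@@](C)(CC[C@H]3Br)[C@@H]24)CC[C@H]1Br | target

**Step count**

Total steps: 12. Longest linear sequence: 9 steps (steps 4–12).

**Steps most likely to fail**

1. Step 3. After ionisation the ion pair may lose a proton (open-chain isopropenyl ketone) or collapse with chloride instead of forming the C–C bond. The fallback sets out from 1 and comes back at 4. Masamune–Brooks homologation of 1 (carbonyldiimidazole, then Mg(O2CCH2CO2Et)2, THF) gives ethyl 7-methyl-3-oxooct-6-enoate F1. Bromonium-induced cyclisation terminated by the β-keto ester (Et2SBr·SbCl5Br, MeNO2, −25 °C) gives racemic ethyl 3-bromo-2,2-dimethyl-6-oxocyclohexane-1-carboxylate F2. Ester hydrolysis and decarboxylation (aq. HCl, AcOH, heat) gives racemic 4-bromo-3,3-dimethylcyclohexan-1-one F3, which is resolved by preparative chromatography on a chiral stationary phase to return to 4.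

2. Step 11. The C4–Br bond may be cleaved at the cathode, and facial selectivity at C1 may erode if the chair with axial bromide reacts, because bromine is only a weak conformational anchor. The fallback sets out from 16 (with 4) and comes back at 19; it avoids reducing conditions and forms the same bond by polar addition at low temperature, though it does not by itself remove the facial-selectivity concern. Deprotonation of 16 with LiN(i-Pr)2, transmetalation with CeCl3 and addition to 4 at −78 °C (acetylide addition, equatorial attack) gives the tertiary propargylic alcohol F4. The gold-catalysed carbocyclisation and oxygen capture of step 10 then gives the tricyclic allylic alcohol F5 (as 19 but with an exocyclic C8=C7 double bond) with loss of the auxiliary. Hydrogen-atom-transfer hydrogenation (Mn(dpm)3, PhSiH3, t-BuOOH, i-PrOH), selective for the trisubstituted olefin and delivering H to C8 from the convex face, returns to 19.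

3. Step 12. Hydrogen-atom transfer may go to C16 instead of C15 (regioisomeric C15 bromide), or bromine transfer may occur on the axial side (C16 epimer). The fallback sets out from 12 and comes back at 20; it keeps the Birch-derived oxygen at C16 and replaces it by bromide with inversion. Protodesilylation of 12 (K2CO3, MeOH) gives the keto amide F6, and the gold cascade of step 10 gives the keto lactone F7. NaBH4 reduction, with hydride entering from the unhindered equatorial direction, gives the axial (16S) alcohol F8. Electroreductive coupling with 4 as in step 11 gives the diol F9. Appel bromination of the secondary alcohol (CBr4, PPh3, inversion) returns to 20; displacement at this hindered centre is expected to be slow.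

**Further compounds**

F1 | step 3 | ethyl 7-methyl-3-oxooct-6-enoate | CCOC(=O)CC(=O)CCC=C(C)C
F2 | step 3 | racemic ethyl 3-bromo-2,2-dimethyl-6-oxocyclohexane-1-carboxylate | CCOC(=O)C1C(=O)CCC(Br)C1(C)C
F3 | step 3 | racemic 4-bromo-3,3-dimethylcyclohexan-1-one | O=C1CCC(Br)C(C)(C)C1
F4 | step 11 | tertiary propargylic alcohol from 16 and 4 (C1 bonded to the alkyne terminus C7) | CC1(C)C[C@](O)(C#CCC[C@@]2(C(=O)N3CCC[C@@H]3COC)C=CCC(C)=C2)CC[C@H]1Br
F5 | step 11 | tricyclic allylic alcohol with exocyclic C8=C7 double bond | CC1(C)C[C@](O)(/C=C2/CC[C@@]34C(=O)O[C@@](C)(CC=C3)[C@@H]24)CC[C@H]1Br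
F6 | step 12 | (2S)-2-(but-3-yn-1-yl)-2-[(2R)-2-(methoxymethyl)pyrrolidine-1-carbonyl]-4-methylcyclohex-3-en-1-one | C#CCC[C@@]1(C(=O)N2CCC[C@@H]2COC)C(=O)CCC(C)=C1
F7 | step 12 | tricyclic keto lactone (C16 ketone, exocyclic C8=C7 methylene) | C=C1CC[C@@]23C(=O)O[C@@](C)(CCC2=O)[C@@H]13
F8 | step 12 | tricyclic (16S)-hydroxy lactone (axial alcohol, exocyclic C8=C7 methylene) | C=C1CC[C@@]23C(=O)O[C@@](C)(CC[C@@H]2O)[C@@H]13
F9 | step 12 | (16S)-16-hydroxy-16-debromo analogue of 20 | CC1(C)C[C@](O)(C[C@H]2CC[C@@]34C(=O)O[C@@](C)(CC[C@@H]3O)[C@@H]24)CC[C@H]1Br
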